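**Plan**

- Cuts: C12–C13 (aldol), C11–C12 (one-carbon homologation), C8=C17 (methylenation), C2–Cl (from a C2 ketone), and ring B at both C6–C7 and C9–C10, which takes the core back to ring A alone.
- Feature used: C6 (the ketone carbon) and C10 (quaternary) are both bonded to C5, and C10 is β to C2 through C1. With C2 as a ketone, ozonolysis of (S)-abscisic acid 1 gives ring A plus C6 as the hydroxy enone aldehyde 2, a 1,3-dielectrophile (C6, C10). C7–C8–C9–C11 of ring B is the acetoacetate 1,3-dinucleophile 3.
- Forward: ring A (from 1) → ring B by a formal (3+3) annulation (C6–C7 by aldol, then ring closure by the C9–C10 bond) → C5 deoxygenation → C2–Cl and C8=CH2 → C12 by Wittig, C13–C16 by aldol, imide closure → C6 ketone last.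
- Stereochemistry: the C5 carbinol of 1 is a temporary control element that sets C6 (chelation) and C10 (tether) and is then replaced by H from the α-face (trans-decalin). C9 comes from equilibration of the β-keto ester, C2 from equatorial hydride delivery followed by SN2 inversion, and C12/C13 from an (R)-oxazolidinone syn-aldol.

Key step: step 2

Remark: locants C1–C17 and C20 are the labdane locants of the target (C2 carries Cl, C4 the geminal methyls, C5/C10 are the ring-fusion carbons, C6 is the ketone carbon, C8 bears the exocyclic CH2 C17, C9 the side chain C11–C16, C20 is the angular methyl; β is the face of C20); β-keto esters 5–11 are written as keto forms with the 9β-ester because C9 equilibrates through the enol until step 7, and C6 is written as the chelation-derived 6β-alcohol, whose epimer would converge at ketone 25.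

**Step 1**
Reactants: 1 (S)-(+)-abscisic acid
Product: 2 (1S)-1-hydroxy-2,6,6-trimethyl-4-oxocyclohex-2-ene-1-carbaldehyde
Conditions: O3, CH2Cl2/MeOH, –78 °C; then Me2S, –78 °C → rt
Reagents that add atoms: ozone, [O-][O+]=O
Why: Ozonolysis with reductive work-up (Criegee mechanism) should cleave the C4=C5 side-chain alkene, the only C=C bond of 1 that does not carry a carbonyl group directly on it and therefore the most electron-rich, and it leaves the tertiary carbinol stereocentre (the later C5) untouched.

**Step 2**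
Reactants: 2 (1S)-1-hydroxy-2,6,6-trimethyl-4-oxocyclohex-2-ene-1-carbaldehyde, 3 1-methoxy-1,3-bis(trimethylsilyloxy)buta-1,3-diene
Product: 5 methyl 5β,6β-dihydroxy-4,4,10β-trimethyl-2,8-dioxodecalin-9β-carboxylate (rings A/B cis-fused, O5 cis to C20), via open-chain titanium aldolate 4 (not isolated)
Conditions: TiCl4 (2.2 equiv), CH2Cl2, –78 °C; then 3 (2.5 equiv), –78 → –20 °C; H2O
Reagents that add atoms: none
Why: Proposed new method: a domino Mukaiyama aldol and Mukaiyama–Michael addition, that is a formal (3+3) annulation of the 1,3-dinucleophile 3 with the 1,3-dielectrophile C6/C10 of 2, is proposed; the closest known reactions are the TiCl4-mediated (3+3) cyclisations of 1,3-bis(silyloxy)dienes with 1,3-dielectrophiles and intramolecular Mukaiyama–Michael additions, but the combination has not been shown on a γ-formyl β,β-disubstituted enone. The terminal carbon of 3 (C7) should add first to the aldehyde, which is activated inside a five-membered chlorotitanium chelate with the C5 alkoxide, to give 4; its remaining silyl enol ether carbon C9 then attacks C10 of the TiCl4-bound enone, and loss of the second silyl group leaves the β-keto ester. Ring B is closed by the C9–C10 bond in a 6-exo-trig mode, the C1=C10 bond lying outside the new ring. C6 is set by the chelate (attack anti to the CMe2 carbon, which also places C7 cis to C10 on the titanium diolate), and C10 is set by C5 of abscisic acid, because the tether can reach C10 only on the face that carries C6, so that C20 ends cis to O5; C9 stays epimerisable. The step needs aldehyde-before-enone chemoselectivity, secured by the much higher electrophilicity of the chelated aldehyde at –78 °C, and C- rather than O-attack at C10, secured because only C9 closes a six-membered ring.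

**Step 3**
Reactants: 5 methyl 5β,6β-dihydroxy-4,4,10β-trimethyl-2,8-dioxodecalin-9β-carboxylate
Product: 6 5β,6β-cyclic thionocarbonate of 5
Conditions: 1,1'-thiocarbonyldiimidazole, DMAP (cat.), PhMe, 80 °C
Reagents that add atoms: 1,1'-thiocarbonyldiimidazole, S=C(n1ccnc1)n1ccnc1
Why: Thiocarbonylation of the cis-5,6-diol: the less hindered secondary 6-hydroxyl is acylated first and the tertiary 5-hydroxyl then closes the five-membered cyclic thionocarbonate, which is the radical precursor for step 4.

**Step 4**
Reactants: 6 5β,6β-cyclic thionocarbonate of 5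
Product: 8 methyl 6β-hydroxy-4,4,10β-trimethyl-2,8-dioxo-5α-decalin-9β-carboxylate (rings A/B trans-fused), via S-stannyl thiocarbonate 7 (not isolated)
Conditions: Bu3SnH, AIBN (cat.), PhMe, 110 °C; then aq. KF, rt
Reagents that add atoms: none
Why: Barton–McCombie deoxygenation of a cyclic thionocarbonate: the stannyl radical adds to sulfur, the adduct fragments at the C5–O bond because this gives the tertiary radical, and Bu3SnH delivers hydrogen to C5 from the α-face, away from the two β-methyl groups on C4 and C10, which sets the trans ring fusion (5α-H) while fluoride work-up frees the 6β-hydroxyl from 7 and the β-keto ester settles as the equatorial 9β-ester.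

**Step 5**
Reactants: 8 methyl 6β-hydroxy-4,4,10β-trimethyl-2,8-dioxo-5α-decalin-9β-carboxylate
Product: 9 6β-triethylsilyl ether of 8
Conditions: Et3SiOTf, 2,6-lutidine, CH2Cl2, –78 → 0 °C; aq. citric acid
Reagents that add atoms: triethylsilyl trifluoromethanesulfonate, CC[Si](CC)(CC)OS(=O)(=O)C(F)(F)F
Why: Silyl triflate silylation protects the hindered axial 6β-hydroxyl so that only the C2 oxygen can react in step 8, and any enol silyl ether formed from the β-keto ester or the ketone is hydrolysed again in the acidic work-up.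

**Step 6**
Reactants: 9 6β-triethylsilyl ether of 8
Product: 11 methyl 2β-hydroxy-4,4,10β-trimethyl-8-oxo-6β-(triethylsilyloxy)-5α-decalin-9β-carboxylate, via sodium enolate 10 (not isolated)
Conditions: NaH, THF, 0 °C; then LiBH(CHMeEt)3, –78 °C; AcOH
Reagents that add atoms: none
Why: The β-keto ester is first stored as its sodium enolate 10, which hydride does not reduce, and the bulky borohydride then attacks the C2 ketone from the equatorial α-side because the axial β-approach is blocked by the syn-axial methyl groups on C4 and C10, which gives the axial 2β-alcohol.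

**Step 7**
Reactants: 11 methyl 2β-hydroxy-4,4,10β-trimethyl-8-oxo-6β-(triethylsilyloxy)-5α-decalin-9β-carboxylate
Product: 12 methyl 2β-hydroxy-4,4,10β-trimethyl-8-methylidene-6β-(triethylsilyloxy)-5α-decalin-9β-carboxylate
Conditions: Ph3PCH3Br, KOCMe3, PhMe, 90 °C
Reagents that add atoms: methyltriphenylphosphonium bromide, C[P+](c1ccccc1)(c1ccccc1)c1ccccc1.[Br-]
Why: Wittig methylenation of the hindered ring ketone of the β-keto ester, a reaction known for this drimane-type 8-oxo 9-ester, installs C17 without touching the ester, and C9 keeps its equatorial ester.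

**Step 8**
Reactants: 12 methyl 2β-hydroxy-4,4,10β-trimethyl-8-methylidene-6β-(triethylsilyloxy)-5α-decalin-9β-carboxylate
Product: 13 methyl 2α-chloro-4,4,10β-trimethyl-8-methylidene-6β-(triethylsilyloxy)-5α-decalin-9β-carboxylate
Conditions: PPh3, CCl4, MeCN, 60 °C
Reagents that add atoms: tetrachloromethane, ClC(Cl)(Cl)Cl
Why: Appel reaction: chloride attacks the axial alkoxyphosphonium ion at C2 from the α-face in an SN2 displacement, so that the configuration is inverted and chlorine ends equatorial (2α, the S configuration of the target), as known for axial steroid alcohols.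

**Step 9**
Reactants: 13 methyl 2α-chloro-4,4,10β-trimethyl-8-methylidene-6β-(triethylsilyloxy)-5α-decalin-9β-carboxylate
Product: 14 2α-chloro-4,4,10β-trimethyl-8-methylidene-6β-(triethylsilyloxy)-5α-decalin-9β-carbaldehyde
Conditions: (Me2CHCH2)2AlH, CH2Cl2, –78 °C; aq. KNaC4H4O6 (tartrate)
Reagents that add atoms: none
Why: Partial reduction of the hindered methyl ester with (Me2CHCH2)2AlH at –78 °C should stop at the aluminium hemiacetal, which gives the aldehyde on work-up, while the chloride, the silyl ether and the alkene are inert.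

**Step 10**
Reactants: 14 2α-chloro-4,4,10β-trimethyl-8-methylidene-6β-(triethylsilyloxy)-5α-decalin-9β-carbaldehyde
Product: 15 9β-(2-methoxyethenyl)-2α-chloro-4,4,10β-trimethyl-8-methylidene-6β-(triethylsilyloxy)-5α-decalin (E/Z mixture)
Conditions: Ph3P(CH2OMe)Cl, KN(SiMe3)2, THF, –78 → 0 °C
Reagents that add atoms: (methoxymethyl)triphenylphosphonium chloride, COC[P+](c1ccccc1)(c1ccccc1)c1ccccc1.[Cl-]
Why: Wittig reaction with the methoxymethylidene ylide adds C12 as an enol ether, and the geometry of the new double bond is of no consequence.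

**Step 11**
Reactants: 15 9β-(2-methoxyethenyl)-2α-chloro-4,4,10β-trimethyl-8-methylidene-6β-(triethylsilyloxy)-5α-decalin
Product: 16 2-(2α-chloro-6β-hydroxy-4,4,10β-trimethyl-8-methylidene-5α-decalin-9β-yl)acetaldehyde
Conditions: HCl (2 M in water), THF, rt
Reagents that add atoms: water, O
Why: Dilute acid hydrolyses the enol ether to the C12 aldehyde and at the same time cleaves the triethylsilyl ether, while the isolated exocyclic alkene and the secondary chloride are stable to these conditions.

**Step 12**
Reactants: 17 (4R)-4-benzyl-1,3-oxazolidin-2-one, 18 3-cyanopropanoic acid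
Product: 19 4-[(4R)-4-benzyl-2-oxo-1,3-oxazolidin-3-yl]-4-oxobutanenitrile
Conditions: N,N'-dicyclohexylcarbodiimide, DMAP (cat.), CH2Cl2, 0 °C → rt
Reagents that add atoms: none
Why: Carbodiimide coupling with DMAP catalysis N-acylates the oxazolidinone and creates no stereocentre.

**Step 13**
Reactants: 16 2-(2α-chloro-6β-hydroxy-4,4,10β-trimethyl-8-methylidene-5α-decalin-9β-yl)acetaldehyde, 19 4-[(4R)-4-benzyl-2-oxo-1,3-oxazolidin-3-yl]-4-oxobutanenitrile
Product: 21 (4R)-4-benzyl-3-[(2R,3S)-2-(cyanomethyl)-3-hydroxy-4-(2α-chloro-6β-hydroxy-4,4,10β-trimethyl-8-methylidene-5α-decalin-9β-yl)butanoyl]-1,3-oxazolidin-2-one, via (Z)-dibutylboron enolate 20 (not isolated)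
Conditions: 19, Bu2BOTf, EtN(CHMe2)2, CH2Cl2, –78 → 0 °C; then 16, –78 → 0 °C; aq. NaH2PO4/Na2HPO4 (pH 7), MeOH, H2O2
Reagents that add atoms: none
Why: Evans syn-aldol reaction: the (Z)-boron enolate 20 reacts with the aldehyde through a closed chair transition state in which the (R)-benzyl auxiliary shields one enolate face, which should give the (12S,13R) syn adduct, and the nitrile and the hindered 6β-hydroxyl do not interfere.

**Step 14**
Reactants: 21 aldol adduct
Product: 22 12-O-tert-butyldimethylsilyl ether of 21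
Conditions: Me3CSiMe2OTf (1.2 equiv), 2,6-lutidine, CH2Cl2, –78 °C
Reagents that add atoms: tert-butyldimethylsilyl trifluoromethanesulfonate, CC(C)(C)[Si](C)(C)OS(=O)(=O)C(F)(F)F
Why: Silylation at –78 °C should take only the unhindered C12 hydroxyl, since the axial 6β-hydroxyl, syn-axial to the methyl groups on C4 and C10, reacts far more slowly, and it keeps C12 out of the later oxidation.

**Step 15**
Reactants: 22 12-O-tert-butyldimethylsilyl ether of 21
Product: 24 (3R)-3-[(1S)-1-(tert-butyldimethylsilyloxy)-2-(2α-chloro-6β-hydroxy-4,4,10β-trimethyl-8-methylidene-5α-decalin-9β-yl)ethyl]pyrrolidine-2,5-dione, via primary amide 23 (not isolated)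
Conditions: [PtH(PMe2OH)(PMe2O)2H] (5 mol %), EtOH/H2O, 80 °C; then Et3N, rt
Reagents that add atoms: water, O
Why: Platinum-catalysed hydration turns the nitrile into the primary amide 23 under neutral conditions, and its nitrogen then attacks the activated N-acyloxazolidinone carbonyl in a 5-exo-trig acyl substitution that closes the succinimide and releases the auxiliary without epimerising C13.

**Step 16**
Reactants: 24 silyl-protected 6β-hydroxy succinimide
Product: 25 12-O-tert-butyldimethylsilyl haterumaimide G (C6 ketone)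
Conditions: Dess–Martin periodinane, pyridine, CH2Cl2, 0 °C → rt
Reagents that add atoms: none
Why: Dess–Martin oxidation converts the only free secondary alcohol into the C6 ketone under non-basic conditions, so that the new β,γ-unsaturated ketone is not isomerised into conjugation and the C5 stereocentre is not enolised.

**Step 17**
Reactants: 25 12-O-tert-butyldimethylsilyl haterumaimide G
Product: 26 haterumaimide G
Conditions: HF·pyridine, THF, 0 °C → rt
Reagents that add atoms: none
Why: Fluoride cleaves the silyl ether under mildly acidic, buffered conditions that leave the β,γ-unsaturated ketone, the chloride and the imide untouched and give the target.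

**Compound list**

1 | (S)-(+)-abscisic acid, (2Z,4E)-5-[(1S)-1-hydroxy-2,6,6-trimethyl-4-oxocyclohex-2-en-1-yl]-3-methylpenta-2,4-dienoic acid | CC1=CC(=O)CC(C)(C)[C@@]1(O)/C=C/C(C)=C\C(=O)O | starting material
2 | (1S)-1-hydroxy-2,6,6-trimethyl-4-oxocyclohex-2-ene-1-carbaldehyde | CC1=CC(=O)CC(C)(C)[C@@]1(O)C=O | intermediate
3 | 1-methoxy-1,3-bis(trimethylsilyloxy)buta-1,3-diene | COC(O[Si](C)(C)C)=CC(=C)O[Si](C)(C)C | starting material
4 | open-chain titanium aldolate, drawn titanium-free as the (5R)-diol with its C8 enol silyl ether | COC(=O)C=C(O[Si](C)(C)C)C[C@@H](O)[C@@]1(O)C(C)=CC(=O)CC1(C)C | intermediate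
5 | methyl 5β,6β-dihydroxy-4,4,10β-trimethyl-2,8-dioxodecalin-9β-carboxylate (A/B cis) | COC(=O)[C@H]1C(=O)C[C@@H](O)[C@]2(O)C(C)(C)CC(=O)C[C@]12C | intermediate
6 | 5β,6β-cyclic thionocarbonate of 5 | COC(=O)[C@H]1C(=O)C[C@H]2OC(=S)O[C@]23C(C)(C)CC(=O)C[C@]13C | intermediate
7 | 6β-O-[(tributylstannylthio)carbonyl] 5α-H keto ester | COC(=O)[C@H]1C(=O)C[C@@H](OC(=O)S[Sn](CCCC)(CCCC)CCCC)[C@H]2C(C)(C)CC(=O)C[C@]12C | intermediate
8 | methyl 6β-hydroxy-4,4,10β-trimethyl-2,8-dioxo-5α-decalin-9β-carboxylate (A/B trans) | COC(=O)[C@H]1C(=O)C[C@@H](O)[C@H]2C(C)(C)CC(=O)C[C@]12C | intermediate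
9 | 6β-triethylsilyl ether of 8 | COC(=O)[C@H]1C(=O)C[C@@H](O[Si](CC)(CC)CC)[C@H]2C(C)(C)CC(=O)C[C@]12C | intermediate
10 | sodium enolate of 9 (C8–O–, C8=C9) | [Na+].COC(=O)C1=C([O-])C[C@@H](O[Si](CC)(CC)CC)[C@H]2C(C)(C)CC(=O)C[C@]12C | intermediate
11 | methyl 2β-hydroxy-4,4,10β-trimethyl-8-oxo-6β-(triethylsilyloxy)-5α-decalin-9β-carboxylate | COC(=O)[C@H]1C(=O)C[C@@H](O[Si](CC)(CC)CC)[C@H]2C(C)(C)C[C@@H](O)C[C@]12C | intermediate
12 | methyl 2β-hydroxy-4,4,10β-trimethyl-8-methylidene-6β-(triethylsilyloxy)-5α-decalin-9β-carboxylate | C=C1C[C@@H](O[Si](CC)(CC)CC)[C@H]2C(C)(C)C[C@@H](O)C[C@]2(C)[C@H]1C(=O)OC | intermediate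
13 | methyl 2α-chloro-4,4,10β-trimethyl-8-methylidene-6β-(triethylsilyloxy)-5α-decalin-9β-carboxylate | C=C1C[C@@H](O[Si](CC)(CC)CC)[C@H]2C(C)(C)C[C@H](Cl)C[C@]2(C)[C@H]1C(=O)OC | intermediate
14 | 2α-chloro-4,4,10β-trimethyl-8-methylidene-6β-(triethylsilyloxy)-5α-decalin-9β-carbaldehyde | C=C1C[C@@H](O[Si](CC)(CC)CC)[C@H]2C(C)(C)C[C@H](Cl)C[C@]2(C)[C@H]1C=O | intermediate
15 | 9β-(2-methoxyethenyl) enol ether from 14 (E/Z) | C=C1C[C@@H](O[Si](CC)(CC)CC)[C@H]2C(C)(C)C[C@H](Cl)C[C@]2(C)[C@H]1C=COC | intermediate
16 | 2-(2α-chloro-6β-hydroxy-4,4,10β-trimethyl-8-methylidene-5α-decalin-9β-yl)acetaldehyde | C=C1C[C@@H](O)[C@H]2C(C)(C)C[C@H](Cl)C[C@]2(C)[C@H]1CC=O | intermediate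
17 | (4R)-4-benzyl-1,3-oxazolidin-2-one | O=C1N[C@H](Cc2ccccc2)CO1 | starting material
18 | 3-cyanopropanoic acid | N#CCCC(=O)O | starting material
19 | 4-[(4R)-4-benzyl-2-oxo-1,3-oxazolidin-3-yl]-4-oxobutanenitrile | N#CCCC(=O)N1[C@H](Cc2ccccc2)COC1=O | intermediate
20 | (Z)-dibutylboron enolate of 19 | N#CC\C=C(/OB(CCCC)CCCC)N1[C@H](Cc2ccccc2)COC1=O | intermediate
21 | syn-aldol adduct, (12S,13R), auxiliary attached | C=C1C[C@@H](O)[C@H]2C(C)(C)C[C@H](Cl)C[C@]2(C)[C@H]1C[C@H](O)[C@@H](CC#N)C(=O)N1[C@H](Cc2ccccc2)COC1=O | intermediate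
22 | 12-O-tert-butyldimethylsilyl ether of 21 | C=C1C[C@@H](O)[C@H]2C(C)(C)C[C@H](Cl)C[C@]2(C)[C@H]1C[C@H](O[Si](C)(C)C(C)(C)C)[C@@H](CC#N)C(=O)N1[C@H](Cc2ccccc2)COC1=O | intermediate
23 | primary amide from hydration of the nitrile of 22 | C=C1C[C@@H](O)[C@H]2C(C)(C)C[C@H](Cl)C[C@]2(C)[C@H]1C[C@H](O[Si](C)(C)C(C)(C)C)[C@@H](CC(N)=O)C(=O)N1[C@H](Cc2ccccc2)COC1=O | intermediate
24 | (3R)-3-[(1S)-1-(tert-butyldimethylsilyloxy)-2-(2α-chloro-6β-hydroxy-4,4,10β-trimethyl-8-methylidene-5α-decalin-9β-yl)ethyl]pyrrolidine-2,5-dione | C=C1C[C@@H](O)[C@H]2C(C)(C)C[C@H](Cl)C[C@]2(C)[C@H]1C[C@H](O[Si](C)(C)C(C)(C)C)[C@H]1CC(=O)NC1=O | intermediate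
25 | 12-O-tert-butyldimethylsilyl haterumaimide G | C=C1CC(=O)[C@H]2C(C)(C)C[C@H](Cl)C[C@]2(C)[C@H]1C[C@H](O[Si](C)(C)C(C)(C)C)[C@H]1CC(=O)NC1=O | intermediate
26 | haterumaimide G | C=C1CC(=O)[C@H]2C(C)(C)C[C@H](Cl)C[C@]2(C)[C@H]1C[C@H](O)[C@H]1CC(=O)NC1=O | target

**Count**

Total step count: 17. Longest linear sequence: 16 steps (steps 1–11 and 13–17; step 12 prepares the aldol partner).

**Steps most likely to fail**

Step 2. The ring-closing conjugate addition may not follow the aldol in the same flask: the titanium aldolate can revert by retro-aldol cleavage, lose water across C6–C7 or lactonise before C9 reaches C10. Fallback, from 2 back to 5 by known reactions: the aldol alone is run (TiCl4, 3, CH2Cl2, –78 °C) and quenched cold to give the open-chain diol β-keto ester F1; the diol is tied up with 2-methoxypropene and pyridinium p-toluenesulfonate as the acetonide F2; ring B is then closed by the base-mediated intramolecular Michael addition of the β-keto ester to the enone (Cs2CO3, MeCN, rt) to give the tricyclic acetonide F3; aqueous CF3CO2H removes the acetonide and gives 5.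

Step 4. Fragmentation of the stannyl adduct radical may be slow or go the wrong way (scission of the secondary C6–O bond, or reduction of the thionocarbonate without C–O scission). Fallback, from 5 to 9: the secondary hydroxyl is silylated first (Et3SiOTf, 2,6-lutidine, –78 °C) to the 6-O-triethylsilyl diol monoether F4, the remaining tertiary hydroxyl is acylated with ClCOCO2Me and DMAP to the C5 methyl oxalate F5, and tin hydride deoxygenation of this tertiary oxalate (Bu3SnH, AIBN, PhMe, 110 °C), in which only the C5–O bond can cleave, gives 9 directly.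

Step 8. E2 loss of the axial alkoxyphosphonium group toward C1 or C3 may outrun substitution. Fallback, from 12 to 13, by substitution with retention on the equatorial epimer: 12 is oxidised with Dess–Martin periodinane to the 2-ketone F6, which is reduced under equilibrating Meerwein–Ponndorf–Verley conditions (Al(OCHMe2)3, Me2CHOH, 80 °C) to the equatorial 2α-alcohol F7, and F7 is converted with SOCl2 followed by catalytic TiCl4 into 13 through collapse of the chlorosulfite with retention, an equatorial leaving group having no anti-periplanar hydrogen for elimination.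

**Further compounds**

F1 | step 2 | methyl (5R)-5-hydroxy-5-[(1S)-1-hydroxy-2,6,6-trimethyl-4-oxocyclohex-2-en-1-yl]-3-oxopentanoate | COC(=O)CC(=O)C[C@@H](O)[C@@]1(O)C(C)=CC(=O)CC1(C)C
F2 | step 2 | acetonide of F1 (5,6-O-isopropylidene) | COC(=O)CC(=O)C[C@H]1OC(C)(C)O[C@@]12C(C)=CC(=O)CC2(C)C
F3 | step 2 | 5β,6β-O-isopropylidene derivative of 5 | COC(=O)[C@H]1C(=O)C[C@H]2OC(C)(C)O[C@]23C(C)(C)CC(=O)C[C@]13C
F4 | step 4 | 6-O-triethylsilyl ether of 5 | COC(=O)[C@H]1C(=O)C[C@@H](O[Si](CC)(CC)CC)[C@]2(O)C(C)(C)CC(=O)C[C@]12C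
F5 | step 4 | C5 methyl oxalate of F4 | COC(=O)[C@H]1C(=O)C[C@@H](O[Si](CC)(CC)CC)[C@]2(OC(=O)C(=O)OC)C(C)(C)CC(=O)C[C@]12C
F6 | step 8 | methyl 4,4,10β-trimethyl-8-methylidene-2-oxo-6β-(triethylsilyloxy)-5α-decalin-9β-carboxylate | C=C1C[C@@H](O[Si](CC)(CC)CC)[C@H]2C(C)(C)CC(=O)C[C@]2(C)[C@H]1C(=O)OC
F7 | step 8 | methyl 2α-hydroxy-4,4,10β-trimethyl-8-methylidene-6β-(triethylsilyloxy)-5α-decalin-9β-carboxylate | C=C1C[C@@H](O[Si](CC)(CC)CC)[C@H]2C(C)(C)C[C@H](O)C[C@]2(C)[C@H]1C(=O)OC
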